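# Proposed total synthesis of hansforester J (26)

## Analysis of the target

Hansforester J (26) is an open-chain triester of four units whose only rings are two benzene rings. Read from the resorcinol end these are unit A, (R)-1-(3,5-dihydroxyphenyl)propan-2-ol (ring A); unit B, (R)-3-hydroxybutanoic acid; unit C, 2,4-dihydroxy-6-[(R)-2-hydroxypropyl]benzoic acid (ring C); and unit D, a second (R)-3-hydroxybutanoic acid with a free hydroxyl. All four stereocentres are R, isolated methyl carbinol carbons, CH(CH3)–O, at least four bonds apart, so none can direct another and each has to be bought in enantiopure form and carried through by reactions that leave its C–O bond intact. Units B and D are β-oxygenated butanoates and lose the β-oxygen by E1cB with base. The side-chain oxygen of unit C lies δ to the benzoate carbonyl, so a free hydroxyl there can close to a mellein-type six-membered lactone and cut the chain. The hardest bond is the ester between the carboxyl on C1 of ring C and the oxygen of unit B, a 2,6-disubstituted, electron-rich benzoate of a secondary alcohol. The strategy rests on reading ring C as a 6-alkylresorcylate in which C1, its carboxyl carbon and C2 are the three carbons of a malonate and C3 to C6 with the propyl chain are the skeleton of a hept-3-en-2-one, so the hindered ester can be in place as a malonate ester before ring C exists if unit B is disguised as a base-stable (R)-pent-4-en-2-yl ester whose C4 later becomes the unit B carboxyl carbon.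

## Retrosynthetic reasoning

**26 from 25.** The four phenols and the hydroxyl of unit D are masked as benzyl ethers in 25. One neutral hydrogenolysis removes all five. No ester oxygen in the chain is benzylic, and no base comes near the two β-acyloxy esters.

**25 from 19 and 24.** The acyl–oxygen bond between the unit B carboxyl and the unit A oxygen is cut. This is the least hindered ester of the molecule (aliphatic acid 19, secondary alcohol 24), and cutting it last joins two large pieces at the end. The forward esterification has to avoid E1cB loss of the aroyloxy group from the activated acid.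

**24 from 21 and 22, 21 from 20.** The aryl–CH2 bond of unit A is cut. The Grignard reagent 23 from bromide 21 opens epoxide 22 at its CH2 group, so the stereocentre comes unchanged from 22. Bromide 21 is the dibenzyl ether of 20. Ring A is thus bought as an aromatic compound, not built.

**19 from 17 through 18.** The carboxyl carbon of unit B is traced back to C4 of the pent-4-en-2-yl ester in 17, and the C4=C5 double bond is the bond cut in the forward sense. This keeps the β-acyloxy acid of unit B out of every basic step before it.

**17 from 16 and 15, 16 from 13, 13 from 12, 15 from 14 from 1.** The ester between the unit D carboxyl and the side-chain oxygen is cut. Unit D cannot pass through an alkoxide-mediated ring construction, so that oxygen travels as a silyl ether (12, 13) and the phenols are benzylated first. The silyl-for-acyl exchange is placed before the alkene cleavage. The one intermediate that can lactonize, 16, is then made at the earliest and simplest stage, and no β-acyloxy ester is present when fluoride is. Acid 15 comes from 1 by acid-catalysed benzylation (14) and saponification.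

**12 from 8 and 5 (key disconnection).** C1–C6 and C2–C3 of ring C are cut. Cutting the ester C–O bond instead would call for acylation by a hindered benzoic acid, and cutting the aryl–carbonyl bond would call for a carbonylation at a doubly ortho-substituted carbon. The ring cuts give malonate 8, which already holds the hindered ester, and enone 5, which holds the side chain and its stereocentre. The forward reaction has to achieve conjugate addition (9), ring closure onto an ester (10) and loss of two hydrogens through an electrophilic bromine source (11), without touching the terminal alkenes or the silyl ether.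

**5 from 3 and 4, 3 from 2 from 1.** The C3=C4 double bond of the enone is cut into aldehyde 3 and the stabilized ylide 4. Aldehyde 3 is the silylated, half-reduced form of 1, which supplies the side-chain stereocentre.

**8 from 6 and 7.** Both ester C–O bonds of the malonate are cut. The symmetric diester from 6 and two molecules of 7 means that either ester may cyclize, and that the alkoxide set free in the ring closure is the one already in the molecule.

## Alternatives that were turned down

**Alternative 1: carbonylative dimerization of one monomer.**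
- Disconnection: the aryl–carbonyl bond at C1 of ring C and the acyl–oxygen bond to unit B are cut together. This shows that units C–D are units A–B plus one carbon, so both halves come from one hydroxy ester, (R)-1-[3,5-bis(benzyloxy)phenyl]propan-2-yl (R)-3-hydroxybutanoate A1.
- Forward key step: A1 is silylated at its hydroxyl and iodinated ortho to the side chain to give the aryl iodide A2. Then A2, carbon monoxide A3 and a second molecule of A1 are joined by alkoxycarbonylation under Pd(OAc)2 A4 and the bisphosphine Xantphos A5 to the protected target A6. Desilylation and hydrogenolysis would finish.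
- For it: it is the most convergent plan, it uses the hidden repeat in the molecule, and it would need roughly nine steps against sixteen here. On step economy it is clearly stronger.
- Against it: the bond-forming event is alcoholysis of an acylpalladium species flanked by a benzyloxy group and a branched alkyl group. The nucleophile is a secondary alcohol that can be used only in about one equivalent, not as solvent. That slow step leaves room for reduction of the iodide and for decarbonylation. The amine base and heat it needs act on two β-oxygenated butanoates (E1cB to crotonates) and let A1 transesterify with itself. The iodination must also prefer the position ortho to the side chain over the one between the two benzyloxy groups.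
- Comparison: the chosen route is longer, but the hindered aryl ester is never made from a hindered acyl donor. It is present in 8 before ring C exists, the ring closure is intramolecular and of a long-established type, and no β-acyloxy ester is in the flask.

**Alternative 2: Diels–Alder construction of ring C.**
- Disconnection: C1–C2 and C5–C6 of ring C are cut. This gives a hex-2-ynoate (C1, C6, the carboxyl and the side chain) and a 1,3-dioxygenated four-carbon diene (C2 to C5).
- Forward key step: the ynoate A7 already carries units A–B as its ester and unit D on its C5 oxygen. It is heated with the diene 1-methoxy-1,3-bis(trimethylsilyloxy)buta-1,3-diene A8. The nucleophilic CH2 end of A8 bonds to the β-carbon of A7, and acidic work-up strips the methoxy group and one silyloxy group to give the resorcylate A9 with both ring C phenols free.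
- For it: like the chosen plan it carries the hindered ester into the ring construction. It does so at the very end, it delivers ring C at the aromatic oxidation level without a dehydrogenation, and it needs no protection of the ring C phenols. On convergence and on these two points it is stronger.
- Against it: a 2-ynoate with an alkyl group on its β-carbon is a poor dienophile. Long heating is needed, during which A8 degrades or adds only in a conjugate sense. The CH2 group of A7 between the alkyne and the acyloxy-bearing carbon is acidic, so isomerization to an allenoate and loss of the unit D carboxylate threaten both the cycloaddition and the esterification that makes A7. Assembling A7 with two β-acyloxy esters already in place costs about as many steps as are saved.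
- Comparison: the chosen route pays with an oxidation step and two phenol protections. It gains a far more reactive acceptor (an enone toward a malonate anion) and a ring-forming step that contains none of the base-sensitive β-acyloxy esters.

**Alternative 3: Danheiser benzannulation of ring A.**
- Disconnection: ring A is taken apart into the four carbons of the 3-substituted cyclobutenone A10, whose substituent is the complete unit B ester chain, and the two carbons of (triisopropylsilyloxy)ethyne A11.
- Forward key step: heating opens A10 by a four-electron electrocyclic reaction, and the ketene so formed adds A11 in a [2+2] sense. A second four-electron ring opening and a six-electron closure give the phenol A12, the A–B monomer as a resorcinol monosilyl ether.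
- For it: the cascade is regiospecific and runs without acid, base or metal, so a β-silyloxy ester is at no risk. On mildness of the ring-forming step it is stronger than the chosen route.
- Against it: it is spent on the easy ring. A 5-alkylresorcinol of this kind is reached here in two steps (20 to 21 to 24), whereas A10 needs a multi-step synthesis of its own and A11 is a sensitive reagent. The differentiation of the two phenols in A12 is of no use, since both end up free. Above all it supplies only the A–B half, and ring C with its hindered ester would still need another plan.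
- Comparison: the chosen route places its ring construction where the difficulty lies and takes ring A from purchased aromatic material.

Key step: step 5

Remark: ring C is numbered as a benzoate throughout (C1 carries the carboxyl carbon, C2 and C4 the oxygens, C6 the side chain), and 1, 4, 6, 7, 20 and 22 are taken as purchased materials in the enantiomeric form named.

## Route

Step 1
Reactants: 1 methyl (R)-3-hydroxybutanoate
Product: 2 methyl (R)-3-(tert-butyldimethylsilyloxy)butanoate
Conditions: TBSCl, imidazole, DMF, 0 °C → rt
Reagents that add atoms: tert-butyldimethylsilyl chloride, CC(C)(C)[Si](C)(C)Cl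
Why: Silylation of a secondary alcohol with a silyl chloride under imidazole catalysis; the stereocentre is not involved.

Step 2
Reactants: 2 methyl (R)-3-(tert-butyldimethylsilyloxy)butanoate
Product: 3 (R)-3-(tert-butyldimethylsilyloxy)butanal
Conditions: i-Bu2AlH (1.05 equiv), CH2Cl2, −78 °C; MeOH, then aq KNaC4H4O6 (potassium sodium tartrate)
Reagents that add atoms: none
Why: Partial reduction of an ester with i-Bu2AlH at −78 °C stops at the aluminium hemiacetal, which gives the aldehyde on work-up; the stereocentre is β to the carbonyl and cannot epimerize.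

Step 3
Reactants: 3 (R)-3-(tert-butyldimethylsilyloxy)butanal; 4 (acetylmethylene)triphenylphosphorane
Product: 5 (R,E)-6-(tert-butyldimethylsilyloxy)hept-3-en-2-one
Conditions: CH2Cl2, rt → 40 °C
Reagents that add atoms: none
Why: Wittig olefination with a stabilized ylide should give the E-enone; the ylide is too weakly basic to eliminate the β-silyloxy group.

Step 4
Reactants: 6 malonyl dichloride; 7 (R)-pent-4-en-2-ol (2.1 equiv)
Product: 8 di[(R)-pent-4-en-2-yl] malonate
Conditions: pyridine (2.2 equiv), CH2Cl2, −10 °C → rt
Reagents that add atoms: none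
Why: Double O-acylation of a secondary alcohol by a diacid chloride; the bonds are formed at the acyl carbon, so both carbinol centres stay R.

Step 5
Reactants: 8 di[(R)-pent-4-en-2-yl] malonate (1.1 equiv); 5 (R,E)-6-(tert-butyldimethylsilyloxy)hept-3-en-2-one (1.0 equiv)
Product: 12 (R)-pent-4-en-2-yl 2,4-dihydroxy-6-[(R)-2-(tert-butyldimethylsilyloxy)propyl]benzoate, via Michael adduct 9 (not isolated), via cyclic dione ester 10 (not isolated), via 3-bromo dione ester 11 (not isolated)
Conditions: NaH and 7 (1.05 equiv each), THF, 0 °C; 8, then 5, 0 °C → 60 °C; then NBS (1.0 equiv), DMF, 0 °C → 60 °C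
Reagents that add atoms: none
Why: The sodium enolate of 8, made with a slight deficit of base so that no free alkoxide meets 5, adds to the β-carbon of the enone (Michael addition, C1–C6 bond) to give 9. Proton transfer then forms the methyl ketone enolate, whose CH2 carbon attacks one of the two constitutionally equivalent ester carbonyls in a favoured 6-(enolendo)-exo-trig Claisen closure (C2–C3 bond) and expels one equivalent of the alkoxide of 7; this deprotonates the acidic dione ester 10, whose stabilized sodium enolate pulls the equilibria forward. NBS then brominates this enolate at C3, between the two carbonyls (11); on warming, the bromine should migrate to C5, since 2-bromo-1,3-diones are reversible bromine donors, and loss of HBr across C5–C6, taken up by the succinimide anion, should leave an ene-dione that enolizes to the aromatic resorcylate 12. The closest known reaction type is the Michael–Claisen annulation of dialkyl malonates with alk-3-en-2-ones to 6-alkyl-2,4-dioxocyclohexanecarboxylates, followed by brominative aromatization to 6-alkylresorcylates. One ring is closed, the six-membered ring C, in the Claisen step; the ring stereocentres at C1 and C6 arise uncontrolled and vanish on aromatization, so no stereocentre is set, and the two R carbinol centres carry no acidic hydrogen and are only carried through. Three selectivities are needed: conjugate addition ahead of γ-deprotonation of 5 (secured by the soft, weakly basic malonate anion and the absence of free alkoxide), a single ester outcome (secured by the symmetric malonate, whose own alkoxide is the only one present), and bromination of the enolate ahead of the terminal alkenes of 10 and of the liberated 7 and ahead of the product arene (secured by the far higher nucleophilicity of the enolate, one equivalent of NBS and 0 °C).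

Step 6
Reactants: 12 (R)-pent-4-en-2-yl 2,4-dihydroxy-6-[(R)-2-(tert-butyldimethylsilyloxy)propyl]benzoate
Product: 13 (R)-pent-4-en-2-yl 2,4-bis(benzyloxy)-6-[(R)-2-(tert-butyldimethylsilyloxy)propyl]benzoate
Conditions: BnBr (2.5 equiv), K2CO3, DMF, 60 °C
Reagents that add atoms: benzyl bromide, BrCc1ccccc1
Why: Williamson etherification of both phenols; the hydrogen-bonded 2-hydroxyl next to the ester needs warm DMF, which the silyl ether and the secondary ester should tolerate.

Step 7
Reactants: 1 methyl (R)-3-hydroxybutanoate
Product: 14 methyl (R)-3-(benzyloxy)butanoate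
Conditions: benzyl 2,2,2-trichloroacetimidate, TfOH (cat.), CH2Cl2/cyclohexane, 0 °C → rt
Reagents that add atoms: benzyl 2,2,2-trichloroacetimidate, N=C(OCc1ccccc1)C(Cl)(Cl)Cl
Why: Acid-catalysed O-benzylation with a trichloroacetimidate needs no base, so the β-hydroxy ester can neither eliminate nor undergo retro-aldol cleavage; the C–O bond at the stereocentre is not broken.

Step 8
Reactants: 14 methyl (R)-3-(benzyloxy)butanoate
Product: 15 (R)-3-(benzyloxy)butanoic acid
Conditions: LiOH, THF/H2O, 0 °C → rt; then 1 M HCl
Reagents that add atoms: lithium hydroxide, [Li+].[OH-]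
Why: Saponification of a methyl ester; at 0 °C to rt the β-benzyloxy group is too poor a leaving group for E1cB loss, and the stereocentre is not α to the carbonyl.

Step 9
Reactants: 13 (R)-pent-4-en-2-yl 2,4-bis(benzyloxy)-6-[(R)-2-(tert-butyldimethylsilyloxy)propyl]benzoate
Product: 16 (R)-pent-4-en-2-yl 2,4-bis(benzyloxy)-6-[(R)-2-hydroxypropyl]benzoate
Conditions: HF·pyridine, pyridine, THF, 0 °C → rt
Reagents that add atoms: none
Why: Fluoride-mediated desilylation under pyridine-buffered acidic conditions frees the alcohol without forming an alkoxide that would attack the neighbouring benzoate carbonyl; 16 is to be used at once.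

Step 10
Reactants: 16 (R)-pent-4-en-2-yl 2,4-bis(benzyloxy)-6-[(R)-2-hydroxypropyl]benzoate; 15 (R)-3-(benzyloxy)butanoic acid
Product: 17 (R)-pent-4-en-2-yl 2,4-bis(benzyloxy)-6-{(R)-2-[(R)-3-(benzyloxy)butanoyloxy]propyl}benzoate
Conditions: EDC·HCl, DMAP (cat.), CH2Cl2, 0 °C → rt
Reagents that add atoms: none
Why: Steglich esterification of a secondary alcohol with a carbodiimide-activated acid; acylation at oxygen keeps both R centres, and the absence of strong base should disfavour lactonization of 16.

Step 11
Reactants: 17 (R)-pent-4-en-2-yl 2,4-bis(benzyloxy)-6-{(R)-2-[(R)-3-(benzyloxy)butanoyloxy]propyl}benzoate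
Product: 18 (R)-4-oxobutan-2-yl 2,4-bis(benzyloxy)-6-{(R)-2-[(R)-3-(benzyloxy)butanoyloxy]propyl}benzoate
Conditions: OsO4 (2 mol %), NaIO4, 2,6-lutidine, 1,4-dioxane/H2O, rt
Reagents that add atoms: osmium tetroxide, O=[Os](=O)(=O)=O; sodium periodate, [Na+].[O-]I(=O)(=O)=O
Why: Lemieux–Johnson oxidation, in which OsO4-catalysed dihydroxylation of the terminal alkene and periodate cleavage of the diol run in one flask, with 2,6-lutidine to suppress over-oxidation; the benzyl ethers and the ester-deactivated arene should not be attacked.

Step 12
Reactants: 18 (R)-4-oxobutan-2-yl 2,4-bis(benzyloxy)-6-{(R)-2-[(R)-3-(benzyloxy)butanoyloxy]propyl}benzoate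
Product: 19 (R)-3-[2,4-bis(benzyloxy)-6-{(R)-2-[(R)-3-(benzyloxy)butanoyloxy]propyl}benzoyloxy]butanoic acid
Conditions: NaClO2, NaH2PO4, 2-methyl-2-butene, t-BuOH/H2O, 0 °C → rt
Reagents that add atoms: sodium chlorite, [Na+].[O-]Cl=O
Why: Pinnick oxidation of the crude aldehyde at pH 3 to 4 with an alkene as hypochlorite scavenger; the mildly acidic medium should prevent E1cB loss of the β-aroyloxy group.

Step 13
Reactants: 20 5-bromobenzene-1,3-diol
Product: 21 1,3-bis(benzyloxy)-5-bromobenzene
Conditions: BnBr (2.2 equiv), K2CO3, acetone, reflux
Reagents that add atoms: benzyl bromide, BrCc1ccccc1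
Why: Williamson etherification of both phenols.

Step 14
Reactants: 21 1,3-bis(benzyloxy)-5-bromobenzene; 22 (R)-2-methyloxirane
Product: 24 (R)-1-[3,5-bis(benzyloxy)phenyl]propan-2-ol, via aryl Grignard reagent 23 (not isolated)
Conditions: Mg, THF, reflux; then CuI (10 mol %), 22, −30 °C → 0 °C; 1 M HCl work-up
Reagents that add atoms: none
Why: Copper-catalysed ring opening of a terminal epoxide by an aryl Grignard reagent at the unsubstituted carbon (SN2); the stereocentre of 22 is not touched, so the R alcohol results.

Step 15
Reactants: 19 (R)-3-[2,4-bis(benzyloxy)-6-{(R)-2-[(R)-3-(benzyloxy)butanoyloxy]propyl}benzoyloxy]butanoic acid; 24 (R)-1-[3,5-bis(benzyloxy)phenyl]propan-2-ol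
Product: 25 (R)-1-[3,5-bis(benzyloxy)phenyl]propan-2-yl (R)-3-[2,4-bis(benzyloxy)-6-{(R)-2-[(R)-3-(benzyloxy)butanoyloxy]propyl}benzoyloxy]butanoate
Conditions: EDC·HCl, DMAP (cat.), CH2Cl2, 0 °C → rt
Reagents that add atoms: none
Why: Steglich esterification between an unhindered aliphatic acid and a secondary alcohol, run cold with little DMAP to limit E1cB loss of the β-aroyloxy group from the activated acid; both carbinol centres keep their configuration.

Step 16
Reactants: 25 (R)-1-[3,5-bis(benzyloxy)phenyl]propan-2-yl (R)-3-[2,4-bis(benzyloxy)-6-{(R)-2-[(R)-3-(benzyloxy)butanoyloxy]propyl}benzoyloxy]butanoate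
Product: 26 hansforester J, (R)-1-(3,5-dihydroxyphenyl)propan-2-yl (R)-3-[2,4-dihydroxy-6-{(R)-2-[(R)-3-hydroxybutanoyloxy]propyl}benzoyloxy]butanoate
Conditions: H2 (1 atm), Pd/C (10 % palladium on carbon), EtOAc/EtOH, rt
Reagents that add atoms: none
Why: Hydrogenolysis of five O-benzyl ethers under neutral conditions; none of the ester C–O bonds is benzylic, so the chain should stay intact.

## Compound list

1 | methyl (R)-3-hydroxybutanoate | C[C@@H](O)CC(=O)OC | starting material
2 | methyl (R)-3-(tert-butyldimethylsilyloxy)butanoate | C[C@@H](O[Si](C)(C)C(C)(C)C)CC(=O)OC | intermediate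
3 | (R)-3-(tert-butyldimethylsilyloxy)butanal | C[C@@H](O[Si](C)(C)C(C)(C)C)CC=O | intermediate
4 | (acetylmethylene)triphenylphosphorane | CC(=O)C=P(c1ccccc1)(c1ccccc1)c1ccccc1 | starting material
5 | (R,E)-6-(tert-butyldimethylsilyloxy)hept-3-en-2-one | CC(=O)/C=C/C[C@@H](C)O[Si](C)(C)C(C)(C)C | intermediate
6 | malonyl dichloride | O=C(Cl)CC(Cl)=O | starting material
7 | (R)-pent-4-en-2-ol | C=CC[C@@H](C)O | starting material
8 | di[(R)-pent-4-en-2-yl] malonate | C=CC[C@@H](C)OC(=O)CC(=O)O[C@H](C)CC=C | intermediate
9 | Michael adduct, di[(R)-pent-4-en-2-yl] 2-[(2R)-2-(tert-butyldimethylsilyloxy)-6-oxoheptan-4-yl]malonate (both epimers at C4 of the heptane chain; not isolated) | C=CC[C@@H](C)OC(=O)C(C(=O)O[C@H](C)CC=C)C(CC(C)=O)C[C@@H](C)O[Si](C)(C)C(C)(C)C | intermediate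
10 | cyclic dione ester, (R)-pent-4-en-2-yl 6-[(R)-2-(tert-butyldimethylsilyloxy)propyl]-2,4-dioxocyclohexane-1-carboxylate (ring diastereomers, present as its sodium enolate; not isolated) | C=CC[C@@H](C)OC(=O)C1C(=O)CC(=O)CC1C[C@@H](C)O[Si](C)(C)C(C)(C)C | intermediate
11 | 3-bromo dione ester, (R)-pent-4-en-2-yl 3-bromo-6-[(R)-2-(tert-butyldimethylsilyloxy)propyl]-2,4-dioxocyclohexane-1-carboxylate (ring diastereomers; not isolated) | C=CC[C@@H](C)OC(=O)C1C(=O)C(Br)C(=O)CC1C[C@@H](C)O[Si](C)(C)C(C)(C)C | intermediate
12 | (R)-pent-4-en-2-yl 2,4-dihydroxy-6-[(R)-2-(tert-butyldimethylsilyloxy)propyl]benzoate | C=CC[C@@H](C)OC(=O)c1c(O)cc(O)cc1C[C@@H](C)O[Si](C)(C)C(C)(C)C | intermediate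
13 | (R)-pent-4-en-2-yl 2,4-bis(benzyloxy)-6-[(R)-2-(tert-butyldimethylsilyloxy)propyl]benzoate | C=CC[C@@H](C)OC(=O)c1c(OCc2ccccc2)cc(OCc2ccccc2)cc1C[C@@H](C)O[Si](C)(C)C(C)(C)C | intermediate
14 | methyl (R)-3-(benzyloxy)butanoate | C[C@@H](OCc1ccccc1)CC(=O)OC | intermediate
15 | (R)-3-(benzyloxy)butanoic acid | C[C@@H](OCc1ccccc1)CC(=O)O | intermediate
16 | (R)-pent-4-en-2-yl 2,4-bis(benzyloxy)-6-[(R)-2-hydroxypropyl]benzoate | C=CC[C@@H](C)OC(=O)c1c(OCc2ccccc2)cc(OCc2ccccc2)cc1C[C@@H](C)O | intermediate
17 | (R)-pent-4-en-2-yl 2,4-bis(benzyloxy)-6-{(R)-2-[(R)-3-(benzyloxy)butanoyloxy]propyl}benzoate | C=CC[C@@H](C)OC(=O)c1c(OCc2ccccc2)cc(OCc2ccccc2)cc1C[C@@H](C)OC(=O)C[C@@H](C)OCc1ccccc1 | intermediate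
18 | (R)-4-oxobutan-2-yl 2,4-bis(benzyloxy)-6-{(R)-2-[(R)-3-(benzyloxy)butanoyloxy]propyl}benzoate | O=CC[C@@H](C)OC(=O)c1c(OCc2ccccc2)cc(OCc2ccccc2)cc1C[C@@H](C)OC(=O)C[C@@H](C)OCc1ccccc1 | intermediate
19 | (R)-3-[2,4-bis(benzyloxy)-6-{(R)-2-[(R)-3-(benzyloxy)butanoyloxy]propyl}benzoyloxy]butanoic acid | OC(=O)C[C@@H](C)OC(=O)c1c(OCc2ccccc2)cc(OCc2ccccc2)cc1C[C@@H](C)OC(=O)C[C@@H](C)OCc1ccccc1 | intermediate
20 | 5-bromobenzene-1,3-diol | Oc1cc(O)cc(Br)c1 | starting material
21 | 1,3-bis(benzyloxy)-5-bromobenzene | Brc1cc(OCc2ccccc2)cc(OCc2ccccc2)c1 | intermediate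
22 | (R)-2-methyloxirane ((R)-propylene oxide) | C[C@@H]1CO1 | starting material
23 | [3,5-bis(benzyloxy)phenyl]magnesium bromide (not isolated) | Br[Mg]c1cc(OCc2ccccc2)cc(OCc2ccccc2)c1 | intermediate
24 | (R)-1-[3,5-bis(benzyloxy)phenyl]propan-2-ol | C[C@@H](O)Cc1cc(OCc2ccccc2)cc(OCc2ccccc2)c1 | intermediate
25 | (R)-1-[3,5-bis(benzyloxy)phenyl]propan-2-yl (R)-3-[2,4-bis(benzyloxy)-6-{(R)-2-[(R)-3-(benzyloxy)butanoyloxy]propyl}benzoyloxy]butanoate | C[C@H](Cc1cc(OCc2ccccc2)cc(OCc2ccccc2)c1)OC(=O)C[C@@H](C)OC(=O)c1c(OCc2ccccc2)cc(OCc2ccccc2)cc1C[C@@H](C)OC(=O)C[C@@H](C)OCc1ccccc1 | intermediate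
26 | hansforester J, (R)-1-(3,5-dihydroxyphenyl)propan-2-yl (R)-3-[2,4-dihydroxy-6-{(R)-2-[(R)-3-hydroxybutanoyloxy]propyl}benzoyloxy]butanoate | C[C@H](Cc1cc(O)cc(O)c1)OC(=O)C[C@@H](C)OC(=O)c1c(O)cc(O)cc1C[C@@H](C)OC(=O)C[C@@H](C)O | target

## Step count and least certain steps

Total step count: 16. Longest linear sequence: 11 steps (steps 1, 2, 3, 5, 6, 9, 10, 11, 12, 15 and 16, from 1 to 26).

**Step 5 (key step).** The ring closure onto a secondary alkyl ester should be slower than with the methyl or ethyl esters for which this annulation is established. The open Michael adduct may then linger, and reversal of the conjugate addition, a second conjugate addition, or γ-deprotonation of unreacted enone with loss of the silyloxy group may take over. In the second stage, if loss of HBr is slow, bromine may be passed on to the electron-rich product ring or across a terminal alkene. Fallback: the ring is built on a primary ester and the hindered ester is then made by O-alkylation of a carboxylate. Setting out from 5, the same one-flask annulation and aromatization with purchased diallyl malonate (C=CCOC(=O)CC(=O)OCC=C; NaH, THF, then NBS) should give allyl 2,4-dihydroxy-6-[(R)-2-(tert-butyldimethylsilyloxy)propyl]benzoate F1. Benzylation (BnBr, K2CO3, DMF) gives allyl 2,4-bis(benzyloxy)-6-[(R)-2-(tert-butyldimethylsilyloxy)propyl]benzoate F2. Allyl transfer to morpholine catalysed by Pd(PPh3)4, which does not depend on access to the hindered carbonyl, frees 2,4-bis(benzyloxy)-6-[(R)-2-(tert-butyldimethylsilyloxy)propyl]benzoic acid F3. A Mitsunobu reaction of F3 with purchased (S)-pent-4-en-2-ol (C=CC[C@H](C)O; PPh3, DIAD, THF) alkylates the carboxylate with inversion and returns to the route at 13.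

**Step 9 (with its consequence for step 10).** The freed hydroxyl lies δ to the benzoate carbonyl, so lactonization by intramolecular transesterification, with loss of the pentenyl alcohol, may occur during desilylation, on silica or while the acylation of step 10 is under way. Fallback: the hydroxyl is freed and acylated while the 2-hydroxyl of ring C is still unprotected. That phenol is far more acidic than the alcohol, so no alkoxide can persist beside it, and as a phenoxide it makes the ester a poor electrophile. Setting out from 12, selective benzylation of the 4-hydroxyl (BnBr 1.05 equiv, K2CO3, acetone, rt; the hydrogen-bonded 2-hydroxyl stays free) gives (R)-pent-4-en-2-yl 4-(benzyloxy)-2-hydroxy-6-[(R)-2-(tert-butyldimethylsilyloxy)propyl]benzoate F4. Desilylation (HF·pyridine, THF) gives (R)-pent-4-en-2-yl 4-(benzyloxy)-2-hydroxy-6-[(R)-2-hydroxypropyl]benzoate F5. Steglich acylation with 15, which should prefer the aliphatic hydroxyl over the chelated phenol, gives (R)-pent-4-en-2-yl 4-(benzyloxy)-6-{(R)-2-[(R)-3-(benzyloxy)butanoyloxy]propyl}-2-hydroxybenzoate F6. Benzylation of the remaining phenol (BnBr, K2CO3, DMF, 60 °C) returns to the route at 17.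

**Step 15.** Once acid 19 is activated as an acyl donor, E1cB loss of the ring C benzoate from its β-position may compete with ester formation, as may rearrangement of the activated acid to an unreactive N-acylurea. Fallback: the ester is made with the acid as nucleophile, so it is never activated. Setting out from 21, the Grignard reagent 23 opens purchased (S)-2-methyloxirane (C[C@H]1CO1) under the conditions of step 14 to give (S)-1-[3,5-bis(benzyloxy)phenyl]propan-2-ol F7. A Mitsunobu reaction of 19 with F7 (PPh3, DIAD, THF, 0 °C) forms the ester with inversion at the carbinol carbon and returns to the route at 25.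

## Further compounds

F1 | step 5 | allyl 2,4-dihydroxy-6-[(R)-2-(tert-butyldimethylsilyloxy)propyl]benzoate | C=CCOC(=O)c1c(O)cc(O)cc1C[C@@H](C)O[Si](C)(C)C(C)(C)C
F2 | step 5 | allyl 2,4-bis(benzyloxy)-6-[(R)-2-(tert-butyldimethylsilyloxy)propyl]benzoate | C=CCOC(=O)c1c(OCc2ccccc2)cc(OCc2ccccc2)cc1C[C@@H](C)O[Si](C)(C)C(C)(C)C
F3 | step 5 | 2,4-bis(benzyloxy)-6-[(R)-2-(tert-butyldimethylsilyloxy)propyl]benzoic acid | OC(=O)c1c(OCc2ccccc2)cc(OCc2ccccc2)cc1C[C@@H](C)O[Si](C)(C)C(C)(C)C
F4 | step 9 | (R)-pent-4-en-2-yl 4-(benzyloxy)-2-hydroxy-6-[(R)-2-(tert-butyldimethylsilyloxy)propyl]benzoate | C=CC[C@@H](C)OC(=O)c1c(O)cc(OCc2ccccc2)cc1C[C@@H](C)O[Si](C)(C)C(C)(C)C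
F5 | step 9 | (R)-pent-4-en-2-yl 4-(benzyloxy)-2-hydroxy-6-[(R)-2-hydroxypropyl]benzoate | C=CC[C@@H](C)OC(=O)c1c(O)cc(OCc2ccccc2)cc1C[C@@H](C)O
F6 | step 9 | (R)-pent-4-en-2-yl 4-(benzyloxy)-6-{(R)-2-[(R)-3-(benzyloxy)butanoyloxy]propyl}-2-hydroxybenzoate | C=CC[C@@H](C)OC(=O)c1c(O)cc(OCc2ccccc2)cc1C[C@@H](C)OC(=O)C[C@@H](C)OCc1ccccc1
F7 | step 15 | (S)-1-[3,5-bis(benzyloxy)phenyl]propan-2-ol | C[C@H](O)Cc1cc(OCc2ccccc2)cc(OCc2ccccc2)c1
A1 | alternative 1 | (R)-1-[3,5-bis(benzyloxy)phenyl]propan-2-yl (R)-3-hydroxybutanoate | C[C@@H](O)CC(=O)O[C@H](C)Cc1cc(OCc2ccccc2)cc(OCc2ccccc2)c1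
A2 | alternative 1 | (R)-1-[3,5-bis(benzyloxy)-2-iodophenyl]propan-2-yl (R)-3-(tert-butyldimethylsilyloxy)butanoate | C[C@@H](O[Si](C)(C)C(C)(C)C)CC(=O)O[C@H](C)Cc1cc(OCc2ccccc2)cc(OCc2ccccc2)c1I
A3 | alternative 1 | carbon monoxide | [C-]#[O+]
A4 | alternative 1 | palladium diacetate, Pd(OAc)2 | CC(=O)[O-].CC(=O)[O-].[Pd+2]
A5 | alternative 1 | Xantphos, 4,5-bis(diphenylphosphino)-9,9-dimethylxanthene | CC1(C)c2cccc(P(c3ccccc3)c3ccccc3)c2Oc2c(P(c3ccccc3)c3ccccc3)cccc21
A6 | alternative 1 | (R)-1-[3,5-bis(benzyloxy)phenyl]propan-2-yl (R)-3-[2,4-bis(benzyloxy)-6-{(R)-2-[(R)-3-(tert-butyldimethylsilyloxy)butanoyloxy]propyl}benzoyloxy]butanoate | C[C@H](Cc1cc(OCc2ccccc2)cc(OCc2ccccc2)c1)OC(=O)C[C@@H](C)OC(=O)c1c(OCc2ccccc2)cc(OCc2ccccc2)cc1C[C@@H](C)OC(=O)C[C@@H](C)O[Si](C)(C)C(C)(C)C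
A7 | alternative 2 | (R)-4-{(R)-1-[3,5-bis(benzyloxy)phenyl]propan-2-yloxy}-4-oxobutan-2-yl (R)-5-[(R)-3-(benzyloxy)butanoyloxy]hex-2-ynoate | C[C@H](Cc1cc(OCc2ccccc2)cc(OCc2ccccc2)c1)OC(=O)C[C@@H](C)OC(=O)C#CC[C@@H](C)OC(=O)C[C@@H](C)OCc1ccccc1
A8 | alternative 2 | 1-methoxy-1,3-bis(trimethylsilyloxy)buta-1,3-diene | COC(O[Si](C)(C)C)=CC(=C)O[Si](C)(C)C
A9 | alternative 2 | (R)-1-[3,5-bis(benzyloxy)phenyl]propan-2-yl (R)-3-[6-{(R)-2-[(R)-3-(benzyloxy)butanoyloxy]propyl}-2,4-dihydroxybenzoyloxy]butanoate | C[C@H](Cc1cc(OCc2ccccc2)cc(OCc2ccccc2)c1)OC(=O)C[C@@H](C)OC(=O)c1c(O)cc(O)cc1C[C@@H](C)OC(=O)C[C@@H](C)OCc1ccccc1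
A10 | alternative 3 | (R)-1-(3-oxocyclobut-1-en-1-yl)propan-2-yl (R)-3-(tert-butyldimethylsilyloxy)butanoate | C[C@@H](O[Si](C)(C)C(C)(C)C)CC(=O)O[C@H](C)CC1=CC(=O)C1
A11 | alternative 3 | (triisopropylsilyloxy)ethyne | C#CO[Si](C(C)C)(C(C)C)C(C)C
A12 | alternative 3 | (R)-1-[3-hydroxy-5-(triisopropylsilyloxy)phenyl]propan-2-yl (R)-3-(tert-butyldimethylsilyloxy)butanoate | C[C@@H](O[Si](C)(C)C(C)(C)C)CC(=O)O[C@H](C)Cc1cc(O)cc(O[Si](C(C)C)(C(C)C)C(C)C)c1
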